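**Strategy.** Flavan numbering (O1, C2, C3, C4, C4a, C5–C8, C8a) is used. Ring C is cut at O1–C8a and C2–C3: O1=C2 becomes O-benzylvanillin, and ring A arrives as a 2-fluoroaryl ketone whose carbonyl is the later C4 methylene. This temporary C4 ketone acidifies C3–H for an aldol to C2 and, sitting on C4a ortho to C8a, activates C8a–F for displacement by the new C2 alkoxide, so one operation closes ring C with the 2,3-trans relationship (thermodynamic). The ketone also keeps the racemate dynamic through retro-oxa-Michael opening, so an asymmetric transfer hydrogenation sets the absolute configuration before C4–O and the benzyl groups are removed by hydrogenolysis.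

Key step: step 4

Remark: compounds 1, 3, 4 and 10 are taken as purchasable; the catalyst antipode in step 5 is assigned by analogy with the facial preference known for chroman-4-ones and would be exchanged for its mirror image if the preference proved opposite.

Step 1
Reactants: 1 3-(benzyloxy)benzaldehyde
Product: 2 1-(benzyloxy)-3-ethenylbenzene
Conditions: Ph3PCH3Br, KOtBu, THF, 0 → 23 °C
Reagents that add atoms: methyltriphenylphosphonium bromide, C[P+](c1ccccc1)(c1ccccc1)c1ccccc1.[Br-]
Why: Wittig methylenation of a non-enolisable aryl aldehyde by the unstabilised ylide; no stereocenter is formed.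

Step 2
Reactants: 3 1-bromo-3-fluoro-5-methoxybenzene; 4 2-(benzyloxy)-N-methoxy-N-methylacetamide
Product: 7 2-(benzyloxy)-1-(2-bromo-6-fluoro-4-methoxyphenyl)ethan-1-one, via aryllithium 5 (not isolated), via lithium hemiaminal alkoxide 6 (not isolated)
Conditions: LiN(iPr)2, THF, −78 °C; then 4, −78 °C; 1 M HCl
Reagents that add atoms: none
Why: Ortho-lithiation should remove the most acidic ring proton, the one flanked by fluorine and bromine, and the aryllithium adds only once to the Weinreb amide because the chelated tetrahedral adduct collapses to the ketone only on acidic work-up (Weinreb ketone synthesis).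

Step 3
Reactants: 2 1-(benzyloxy)-3-ethenylbenzene; 7 2-(benzyloxy)-1-(2-bromo-6-fluoro-4-methoxyphenyl)ethan-1-one
Product: 9 2-(benzyloxy)-1-{2-[2-(3-benzyloxyphenyl)ethyl]-6-fluoro-4-methoxyphenyl}ethan-1-one, via alkylborane 8 (not isolated)
Conditions: 9-BBN-H, THF, 23 °C; then 7, PdCl2(dppf) (5 mol %), K3PO4, DMF/H2O, 60 °C
Reagents that add atoms: none
Why: Anti-Markovnikov hydroboration of the styrene gives a primary alkylborane that enters a B-alkyl Suzuki–Miyaura coupling, the C–Br bond (activated by the ortho acyl group) adding to zerovalent palladium far faster than the C–F bond, so the saturated two-carbon bridge is installed directly.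

Step 4
Reactants: 9 2-(benzyloxy)-1-{2-[2-(3-benzyloxyphenyl)ethyl]-6-fluoro-4-methoxyphenyl}ethan-1-one; 10 4-(benzyloxy)-3-methoxybenzaldehyde
Product: 13 rac-(2R,3R)-3-(benzyloxy)-2-[4-(benzyloxy)-3-methoxyphenyl]-5-[2-(3-benzyloxyphenyl)ethyl]-7-methoxy-2,3-dihydro-4H-chromen-4-one, via potassium enolate 11 (not isolated), via potassium aldolate 12 (not isolated)
Conditions: KN(SiMe3)2 (1.1 equiv), THF, −78 °C; 10; then DMF, −78 → 40 °C; then AcOH, NaOAc, 23 °C
Reagents that add atoms: none
Why: The potassium enolate 11 adds through C3 to the aldehyde carbon of 10 (C2–C3 bond), and the alkoxide O1 of aldolate 12 then attacks C8a, whose fluoride is activated by the ortho C4 carbonyl, by addition–elimination with loss of fluoride (O1–C8a bond). The closest known reaction types are the crossed aldol addition of an α-alkoxy aryl ketone and the intramolecular SNAr closure of 2-fluoroaryl ketones to chroman-4-ones, run here as one domino aldol–SNAr annulation. Ring C closes in the 6-exo mode, O1 adding to the ring carbon C8a of the arene while fluoride leaves. C2 and C3 are set under thermodynamic control: the aldol is reversible before closure and C3 enolises after it, which should lead to the 2,3-trans isomer with the C2 aryl and C3 benzyloxy groups both equatorial, as the racemate. The step needs the aldolate to cyclise faster than it loses hydroxide and needs O1 rather than O3 to attack the arene; the single C–F bond ortho to the acyl group, the benzyl cap on O3, the non-enolisable aldehyde and the non-nucleophilic base secure this.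

Step 5
Reactants: 13 rac-(2R,3R)-3-(benzyloxy)-2-[4-(benzyloxy)-3-methoxyphenyl]-5-[2-(3-benzyloxyphenyl)ethyl]-7-methoxy-2,3-dihydro-4H-chromen-4-one
Product: 15 (2R,3S,4S)-3-(benzyloxy)-2-[4-(benzyloxy)-3-methoxyphenyl]-5-[2-(3-benzyloxyphenyl)ethyl]-7-methoxy-3,4-dihydro-2H-chromen-4-ol, via 2'-hydroxychalcone 14 (not isolated)
Conditions: RuCl[(R,R)-TsDPEN](p-cymene) (2 mol %), HCO2H (3 equiv), DBU (4 equiv), MeCN, 40 °C
Reagents that add atoms: none
Why: Asymmetric transfer hydrogenation with dynamic kinetic resolution: DBU should interconvert the enantiomers of 13 by E1cB opening to the achiral chalcone 14 and oxa-Michael re-closure, while the (R,R)-configured ruthenium hydride reduces the (2R,3R)-ketone faster and delivers hydride to the C4 face anti to the C3 benzyloxy group, which fixes C2 as R and C3 as S and makes C4 S (3,4-cis).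

Step 6
Reactants: 15 (2R,3S,4S)-3-(benzyloxy)-2-[4-(benzyloxy)-3-methoxyphenyl]-5-[2-(3-benzyloxyphenyl)ethyl]-7-methoxy-3,4-dihydro-2H-chromen-4-ol
Product: 16 shanciol B
Conditions: H2 (1 atm), Pd(OH)2/C, EtOAc/MeOH/AcOH, 23 °C
Reagents that add atoms: none
Why: Catalytic hydrogenolysis should remove the three benzyl ethers and the C4 hydroxyl, which is benzylic to ring A and activated by the ortho O1 and the para methoxy group, while C2 and C3 are untouched and the hindered ring C2–O1 bond is cleaved more slowly.

**Compound list**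

1 | 3-(benzyloxy)benzaldehyde | O=Cc1cccc(OCc2ccccc2)c1 | starting material
2 | 1-(benzyloxy)-3-ethenylbenzene | C=Cc1cccc(OCc2ccccc2)c1 | intermediate
3 | 1-bromo-3-fluoro-5-methoxybenzene | COc1cc(F)cc(Br)c1 | starting material
4 | 2-(benzyloxy)-N-methoxy-N-methylacetamide | CON(C)C(=O)COCc1ccccc1 | starting material
5 | (2-bromo-6-fluoro-4-methoxyphenyl)lithium, formed in the flask | COc1cc(F)c([Li])c(Br)c1 | intermediate
6 | lithium 2-(benzyloxy)-1-(2-bromo-6-fluoro-4-methoxyphenyl)-1-[methoxy(methyl)amino]ethan-1-olate, formed in the flask | COc1cc(F)c(C([O-])(COCc2ccccc2)N(C)OC)c(Br)c1.[Li+] | intermediate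
7 | 2-(benzyloxy)-1-(2-bromo-6-fluoro-4-methoxyphenyl)ethan-1-one | COc1cc(F)c(C(=O)COCc2ccccc2)c(Br)c1 | intermediate
8 | 9-[2-(3-benzyloxyphenyl)ethyl]-9-borabicyclo[3.3.1]nonane, formed in the flask | C1CC2CCCC(C1)B2CCc1cccc(OCc2ccccc2)c1 | intermediate
9 | 2-(benzyloxy)-1-{2-[2-(3-benzyloxyphenyl)ethyl]-6-fluoro-4-methoxyphenyl}ethan-1-one | COc1cc(F)c(C(=O)COCc2ccccc2)c(CCc2cccc(OCc3ccccc3)c2)c1 | intermediate
10 | 4-(benzyloxy)-3-methoxybenzaldehyde (O-benzylvanillin) | COc1cc(C=O)ccc1OCc1ccccc1 | starting material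
11 | potassium (Z)-enolate of 9, formed in the flask | COc1cc(F)c(/C([O-])=C/OCc2ccccc2)c(CCc2cccc(OCc3ccccc3)c2)c1.[K+] | intermediate
12 | potassium aldolate from 11 and 10 (mixture of diastereomers, racemic), formed in the flask | COc1cc(F)c(C(=O)C(OCc2ccccc2)C([O-])c2ccc(OCc3ccccc3)c(OC)c2)c(CCc2cccc(OCc3ccccc3)c2)c1.[K+] | intermediate
13 | rac-(2R,3R)-3-(benzyloxy)-2-[4-(benzyloxy)-3-methoxyphenyl]-5-[2-(3-benzyloxyphenyl)ethyl]-7-methoxy-2,3-dihydro-4H-chromen-4-one (2,3-trans; racemate, one enantiomer drawn) | COc1cc(CCc2cccc(OCc3ccccc3)c2)c2c(c1)O[C@H](c1ccc(OCc3ccccc3)c(OC)c1)[C@@H](OCc1ccccc1)C2=O | intermediate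
14 | (Z)-2-(benzyloxy)-3-[4-(benzyloxy)-3-methoxyphenyl]-1-{2-[2-(3-benzyloxyphenyl)ethyl]-6-hydroxy-4-methoxyphenyl}prop-2-en-1-one, formed in the flask | COc1cc(O)c(C(=O)/C(OCc2ccccc2)=C/c2ccc(OCc3ccccc3)c(OC)c2)c(CCc2cccc(OCc3ccccc3)c2)c1 | intermediate
15 | (2R,3S,4S)-3-(benzyloxy)-2-[4-(benzyloxy)-3-methoxyphenyl]-5-[2-(3-benzyloxyphenyl)ethyl]-7-methoxy-3,4-dihydro-2H-chromen-4-ol | COc1cc(CCc2cccc(OCc3ccccc3)c2)c2c(c1)O[C@H](c1ccc(OCc3ccccc3)c(OC)c1)[C@@H](OCc1ccccc1)[C@H]2O | intermediate
16 | shanciol B, (2R,3S)-2-(4-hydroxy-3-methoxyphenyl)-5-[2-(3-hydroxyphenyl)ethyl]-7-methoxy-3,4-dihydro-2H-chromen-3-ol | COc1cc(CCc2cccc(O)c2)c2c(c1)O[C@H](c1ccc(O)c(OC)c1)[C@@H](O)C2 | target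

**Step count.** Total: 6 steps. Longest linear sequence: 5 steps (3 → 7 → 9 → 13 → 15 → 16; the branch 1 → 2 joins at step 3).

**Steps most likely to fail**

1. Step 4 (key step). Loss of hydroxide from aldolate 12 to the fluoro-chalcone, or retro-aldol, may outrun the attack of O1 on C8a, so that ring C does not close. The fallback changes the order of events to the classical chalcone route and sets out from 9. KOH in DMSO/H2O at 80 °C replaces the activated fluoride by hydroxide (SNAr) to give 2-(benzyloxy)-1-{2-[2-(3-benzyloxyphenyl)ethyl]-6-hydroxy-4-methoxyphenyl}ethan-1-one F1. Claisen–Schmidt condensation of F1 with 10 (KOH, EtOH, 23 °C) gives chalcone 14, and buffered oxa-Michael closure (NaOAc, EtOH, reflux) comes back to the route at 13.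

2. Step 5. Ring opening and re-closure may be too slow relative to hydride transfer, so that the mismatched enantiomer accumulates or is reduced with poor selectivity, or the transient enone 14 may itself be reduced. The fallback replaces the dynamic process by a resolution with recycling and sets out from 13. The same catalyst under base-free conditions (HCO2H/Et3N 5:2, 23 °C) reduces only the matched enantiomer to 15 (kinetic resolution). The unreacted (2S,3S)-enantiomer of 13 F2 is separated, racemised in its own flask (DBU, toluene, 60 °C) in the absence of any hydride source, and resubmitted. The fallback comes back to the route at 15.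

3. Step 6. Hydrogenolysis of the C4–OH may be incomplete, or over-reduction may cleave the C2–O1 bond once the phenols are free. The fallback separates deoxygenation from deprotection and sets out from 15. Ionic reduction (Et3SiH, CF3CO2H, CH2Cl2, −20 °C) through the C4 cation, which is stabilised by O1 and the C7 methoxy group, gives (2R,3S)-3-(benzyloxy)-2-[4-(benzyloxy)-3-methoxyphenyl]-5-[2-(3-benzyloxyphenyl)ethyl]-7-methoxy-3,4-dihydro-2H-chromene F3. Neutral debenzylation (H2, Pd(OH)2/C, EtOAc/MeOH, 23 °C) then comes back to the route at 16.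

Further compounds
F1 | step 4 | 2-(benzyloxy)-1-{2-[2-(3-benzyloxyphenyl)ethyl]-6-hydroxy-4-methoxyphenyl}ethan-1-one | COc1cc(O)c(C(=O)COCc2ccccc2)c(CCc2cccc(OCc3ccccc3)c2)c1
F2 | step 5 | (2S,3S)-3-(benzyloxy)-2-[4-(benzyloxy)-3-methoxyphenyl]-5-[2-(3-benzyloxyphenyl)ethyl]-7-methoxy-2,3-dihydro-4H-chromen-4-one | COc1cc(CCc2cccc(OCc3ccccc3)c2)c2c(c1)O[C@@H](c1ccc(OCc3ccccc3)c(OC)c1)[C@H](OCc1ccccc1)C2=O
F3 | step 6 | (2R,3S)-3-(benzyloxy)-2-[4-(benzyloxy)-3-methoxyphenyl]-5-[2-(3-benzyloxyphenyl)ethyl]-7-methoxy-3,4-dihydro-2H-chromene | COc1cc(CCc2cccc(OCc3ccccc3)c2)c2c(c1)O[C@H](c1ccc(OCc3ccccc3)c(OC)c1)[C@@H](OCc1ccccc1)C2
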